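**Assumption:** the target formula fixes C1, C4, C1' and C4' but not the sense of the C7–C5' axis, so the axis is left uncontrolled and rotamers, if stable, are carried together.

## Structural features

The target consists of two identical 8-hydroxycalamenene units, each a tetralin in which an aromatic ring (ring A or ring C) carrying a phenol on C8 and a methyl group on C6 is fused through C4a and C8a to a saturated ring (ring B or ring D) carrying a methyl group on C1 and an isopropyl group on C4. The units are joined unsymmetrically by one biaryl bond from C7 of ring A, ortho to the C8 hydroxyl, to C5' of ring C, para to the C8' hydroxyl, so the axis is flanked by O8, the C6 methyl, the C6' methyl and C4a'. All four stereocentres are benzylic CH carbons; they form two 1,4-pairs (C1/C4 and C1'/C4'), trans in each ring (1S,4R and 1'S,4'R), no two are adjacent, and no functional group remains next to any of them. The electron-rich phenols are sensitive to oxidants and electrophiles and are best carried as methyl ethers, and the benzylic tertiary C–H bonds can be lost to strong acid, to oxidants or to catalysts that move double bonds. The real difficulty is twofold: the crowded ortho–para biaryl bond, which would be hard to make once C4' with its isopropyl group stands peri to C5', and the remote 1,4-trans relation, which must be set at C4 and C4' without a neighbouring handle. For the second point it matters that the peri neighbour of C4' is ring A on C5' and not a hydrogen as at C5, so ring D is the more biased of the two rings. The key step uses the fact that, with oxygen on C8 and C8', C4a and C4a' are the only free positions ortho to C8a and C8a': an open bisabolane chain on C8a (C1 to C4 plus the 2-propenyl carbons) lacks only the C4–C4a bond, the same holds in the primed half, and both bonds can be closed in one operation to form rings B and D.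

## Logic of the disconnections

**20 ⇒ 19.** The two O–CH3 bonds on O8 and O8' are cut. The methyl ethers direct the metalation, survive organolithiums, fluoride, peracid and Lewis acid, and prevent O-alkylation during ring closure. The skeleton is not simplified, but every earlier step is freed from phenol chemistry. The forward ether cleavage must not touch benzylic C–H bonds, so no alkene may be left at that stage.

**19 ⇒ 18.** Two pairs of C–H bonds on the isopropyl groups are cut, which turns each into a 2-propenyl group. That alkene is the natural residue of an allyl cation captured at C4. The gain is the retron for a cation–arene closure. The forward hydrogenation must not move the double bond to C4, which is both allylic and benzylic.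

**18 ⇒ 17.** The C4–C4a and C4'–C4a' bonds are cut, opening rings B and D together. C4a and C4a' are the only free carbons ortho to the chains, so the position of closure is not in doubt. Two rings and two stereocentres are removed and a flexible dimeric bisabolane is left. The forward step must ionise two secondary allylic carbinols cleanly, close six-membered rings only, and set C4 and C4' trans to C1 and C1' under control of the existing centres. The carbinol configuration in 17 is deliberately left undefined because ionisation destroys it.

**17 ⇒ 16 ⇒ 15.** The C4–O and C4'–O bonds are cut and the double bond is moved back to the trisubstituted position by way of the epoxide. This places the oxygen exactly where the cation is needed, starting from the plain prenyl terminus of a bisabolane. The chain simplifies to an unfunctionalised homoprenyl group. The forward epoxide opening must remove a methyl hydrogen and not a C3 hydrogen.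

**15 ⇒ 14 ⇒ 8 + 11.** The C1–C2 and C1'–C2' bonds are cut, after exchanging the C1–H and C1'–H bonds for C–B bonds. A benzylic carbamate can be lithiated, borylated and rearranged stereospecifically, so C1 and C1' are set without any neighbouring group. The molecule falls into one biaryl core with two C2 arms and two molecules of the same C6 boronate. Two independent lithiation–borylation events must each proceed with full stereochemical fidelity, and the protodeboronation must be retentive.

**11 ⇒ 9.** The C–B bond is cut. The boronate is one step from a commercial bromide. The Grignard reagent must not rearrange.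

**8 ⇒ 6 + 7, and 6 ⇒ 5.** The carbamate C–O bonds and then the carbinol C–H bonds are cut. An aryl methyl ketone is the standard substrate for catalytic asymmetric reduction, and the carbamoyl chloride is a bulk chemical of which two molecules are needed. Both stereocentres are replaced by carbonyl groups. One catalyst must reduce two different aryl ketones with the same facial sense.

**5 ⇒ 3.** The C8a–C(acetyl) and C8a'–C(acetyl) bonds are cut. Each lies ortho to a methoxy group that can direct metalation. A bare dimethoxy-dimethyl biaryl remains. The forward step needs two ortho-lithiations in one flask and, in ring C, the choice of C8a' over C7'.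

**3 ⇒ 1 + 2.** The C7–C5' bond is cut. At this stage the axis has only three small ortho groups and no peri substituent, so a standard cross-coupling suffices. Two commercial cresol-type rings result. The doubly ortho-substituted ring is placed on the halide so that the boronic acid is not lost to protodeboronation.

## Other disconnections considered

Alternative 1: The cut is the C7–C5' biaryl bond, made after raising the C6' methyl carbon to a carboxyl carbon tied to O8 as an ester. The precursor is the ester A1, which links O8 of a complete ring A/B half to that carboxyl carbon of a complete, C5'-brominated ring C/D half. In the forward key step A1 would undergo palladium-catalysed intramolecular C–H arylation (Pd(OAc)2, PPh3, NaOAc, hot N,N-dimethylacetamide): oxidative addition into C5'–Br, acetate-assisted metalation of C7–H and reductive elimination would give the six-membered lactone A2.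
- In favour: the bond is made intramolecularly through a six-membered tether, which is the strongest answer to a biaryl with four ortho groups. The junction is as unambiguous as in the chosen plan. The lactone bridge of A2 could be opened with a chiral nucleophile or hydride to set the axis deliberately; on control of the axis this plan is better than the chosen one.
- Against: two different, fully cyclised halves are required, so the 1,4-trans problem at C4 and C4' must be solved twice in separate series and the identity of the two monomers is not used. The C5'–Br bond of A1 lies between the carboxyl-bearing C6' and C4a' with its peri isopropyl group, a demanding site for oxidative addition. After the key step the lactone carbonyl of A2 must be taken down to the C6' methyl group in two further reductive operations before O-demethylation.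
- Comparison: on structure it is convergent but unsymmetrical, against a two-directional plan. On mechanism the metal-mediated closure on a finished skeleton avoids cationic conditions next to benzylic centres, which is an equal or slightly better point, but it sets no stereocentre. On step economy it is clearly longer.

Alternative 2: The cut is through two bonds of ring C, C4a'–C8a' and C5'–C6', a retro-[4+2] that also opens ring D. The precursor A3 has ring A bonded through an alkyne (the future C5' and C4a') to a chain that carries C4' and C1' as preset stereocentres and ends in a 2-silyloxy diene (C8a'=C8'–C7'=C6'). In the forward key step A3 would be heated to effect the intramolecular Diels–Alder reaction, and a quinone oxidant (DDQ) in the same flask would aromatise ring C to give A4.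
- In favour: the crowded axis is never made by coupling; it begins as an unhindered aryl–alkyne bond. This is equal to the chosen plan in avoiding a late hindered coupling. It is better in that the tether fixes the whole substitution pattern of ring C. C4' is set in an open chain and not touched by the key step, so its configuration is more certain than in the chosen plan.
- Against: an electron-rich diene and an unactivated alkyne call for high temperature. The silyl dienol ether of A3 must be made with defined geometry and is sensitive to acid. The oxidant meets four benzylic C–H bonds and an electron-rich arene. The ring A/B half still needs its own answer to C4, and the two different O-protecting groups of A4 mean two deprotections.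
- Comparison: on structure it is linear and unsymmetrical. On mechanism it is pericyclic and stereochemically neutral, against a cationic closure with substrate control. On step economy it is markedly longer, because of the acyclic precursor with 1,4-stereocentres and the separate ring A/B synthesis.

Alternative 3: The cut is at C3–C4 and C4–C4a in each half, after placing a carbonyl on C3 and C3'. C4 with its isopropyl group goes back to the diazoalkane A6 (1-diazo-2-methylpropane), leaving the biaryl bis(3-methylindan-1-one) A5. In the forward key step Sc(OTf)3 would activate each indanone carbonyl of A5, A6 would add, and loss of N2 with migration of the aryl carbon would give the bis(2-tetralone) A7.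
- In favour: it is also two-directional, so it equals the chosen plan in using the repeating unit. C4 and C4' in A7 are benzylic and alpha to a ketone, hence epimerisable. This offers a thermodynamic route to trans that the chosen plan lacks, and is better on that point if trans is the more stable arrangement. The five-membered acylations leading to A5 are easy.
- Against: A6 is a non-stabilised diazoalkane that must be generated and used cold. Each carbonyl of A5 must prefer aryl over methylene migration, and in ring D the migrating carbon C4a' sits next to the biaryl bond. A7 is itself a ketone and can be homologated again. Both C3 carbonyls of A7 must later be removed by a strongly basic or a two-stage reductive deoxygenation.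
- Comparison: on structure it is equal. On mechanism it carries more selectivity questions (migration, over-reaction) but has a better handle on C4. On step economy it is worse, because two deoxygenations replace one clean hydrogenation.

Key step: step 10

## Route

Step 1
Reactants: 1 2-bromo-3-methylanisole; 2 (4-methoxy-2-methylphenyl)boronic acid
Product: 3 2,4'-dimethoxy-2',6-dimethylbiphenyl (ring A bonded through C7 to C5' of ring C)
Conditions: Pd(OAc)2 (2 mol %), SPhos (4 mol %), K3PO4, toluene–H2O, 100 °C
Reagents that add atoms: none
Why: Suzuki–Miyaura coupling; the bulky biarylphosphine makes a tri-ortho-substituted biaryl accessible, and the doubly ortho-substituted ring is the bromide so that the boronic acid, with one ortho group, resists protodeboronation. No stereocentre is formed.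

Step 2
Reactants: 3 2,4'-dimethoxy-2',6-dimethylbiphenyl
Product: 5 3,5'-diacetyl-2,4'-dimethoxy-2',6-dimethylbiphenyl (C8a/C8a' diacetyl), via 3,5'-dilithio biaryl 4 (not isolated)
Conditions: n-BuLi (2.6 equiv), TMEDA, Et2O, 0 °C to rt; MeC(O)N(OMe)Me (3 equiv), −78 °C to rt; then H2O
Reagents that add atoms: N-methoxy-N-methylacetamide, CON(C)C(C)=O
Why: Directed ortho-metalation; each methoxy group directs lithiation to its free ortho carbon, C8a in ring A (the other ortho carbon is C7) and C8a' in ring C (C7' is wedged between methoxy and methyl), as in the 3,3'-dilithiation of 2,2'-dimethoxybiaryls. The N-methoxy-N-methyl amide transfers one acetyl group per aryllithium and stops at the ketone.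

Step 3
Reactants: 5 3,5'-diacetyl-2,4'-dimethoxy-2',6-dimethylbiphenyl
Product: 6 (1S,1'S)-1,1'-(2,4'-dimethoxy-2',6-dimethylbiphenyl-3,5'-diyl)di(ethan-1-ol)
Conditions: RuCl[(S,S)-TsDPEN](p-cymene) (cat.), HCO2H–Et3N (5:2), DMF, 40 °C
Reagents that add atoms: none
Why: Asymmetric transfer hydrogenation of aryl methyl ketones (Noyori type); the (S,S)-catalyst delivers hydride to the Re face of each carbonyl as it does for acetophenone, so both carbinol centres are set as S under catalyst control. The two reductions are independent, so a wrong reduction at one site ends up mainly in a separable diastereomer.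

Step 4
Reactants: 6 (1S,1'S)-diol; 7 N,N-diisopropylcarbamoyl chloride (2.5 equiv in all)
Product: 8 (1S,1'S)-bis(N,N-diisopropylcarbamate) of 6
Conditions: Et3N (3 equiv), DMAP (cat.), toluene, 90 °C
Reagents that add atoms: N,N-diisopropylcarbamoyl chloride (second equivalent of 7), CC(C)N(C(C)C)C(=O)Cl
Why: O-Carbamoylation by nucleophilic acyl substitution, one molecule of 7 per hydroxyl group, so two molecules are consumed for each molecule of 6. No bond to a stereocentre is broken, so both centres stay S; the carbamate is the directing and leaving group for step 6.

Step 5
Reactants: 9 5-bromo-2-methylpent-2-ene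
Product: 11 4,4,5,5-tetramethyl-2-(4-methylpent-3-en-1-yl)-1,3,2-dioxaborolane, via (4-methylpent-3-en-1-yl)magnesium bromide 10 (not isolated)
Conditions: Mg, THF, 40 °C; i-PrOBpin, −78 °C to rt; then H2O
Reagents that add atoms: 2-isopropoxy-4,4,5,5-tetramethyl-1,3,2-dioxaborolane, CC(C)OB1OC(C)(C)C(C)(C)O1
Why: Grignard formation and borylation with an alkoxyboronate. The homoallylic Grignard reagent keeps its open form because the cyclopropylcarbinyl isomer would be a tertiary carbanion.

Step 6
Reactants: 8 (1S,1'S)-bis(N,N-diisopropylcarbamate); 11 homoprenyl pinacol boronate (3 equiv in all)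
Product: 14 3,5'-bis[(2S)-6-methyl-2-(4,4,5,5-tetramethyl-1,3,2-dioxaborolan-2-yl)hept-5-en-2-yl]-2,4'-dimethoxy-2',6-dimethylbiphenyl, via dilithiated bis-carbamate 12 (not isolated), via dilithium bis-boronate complex 13 (not isolated)
Conditions: s-BuLi (2.6 equiv), Et2O, −78 °C; 11 (3 equiv), −78 °C; MgBr2·OEt2, MeOH, −78 °C to rt; then H2O
Reagents that add atoms: homoprenyl pinacol boronate (second equivalent of 11), CC(C)=CCCB1OC(C)(C)C(C)(C)O1
Why: Lithiation–borylation (a 1,2-metallate rearrangement of the Matteson type), one molecule of 11 per carbamate; carbamate-directed benzylic deprotonation with retention gives 12, the pinacol boronate is captured with retention to give 13, and the homoprenyl group migrates from boron to carbon anti to the departing carbamate, with inversion, so C1 and C1' of 14 are both S. MgBr2 with MeOH speeds the migration and suppresses reversal of the boronate complex, the path by which ortho-substituted aryl substrates lose stereochemical purity.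

Step 7
Reactants: 14 (S,S)-bis(tertiary pinacol boronate)
Product: 15 3,5'-bis[(2S)-6-methylhept-5-en-2-yl]-2,4'-dimethoxy-2',6-dimethylbiphenyl
Conditions: Bu4NF·3H2O, n-pentane, 45 °C
Reagents that add atoms: none
Why: Fluoride-promoted protodeboronation of tertiary benzylic boronic esters; the fluoroboronate is protonated at carbon by water with retention, which fixes C1 and C1' as S. The alkenes and aryl ethers are inert.

Step 8
Reactants: 15 (S,S)-bis-homoprenyl biaryl
Product: 16 3,5'-bis[(2S)-4-(3,3-dimethyloxiran-2-yl)butan-2-yl]-2,4'-dimethoxy-2',6-dimethylbiphenyl (epoxide epimers)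
Conditions: mCPBA (2.2 equiv), NaHCO3, CH2Cl2, 0 °C
Reagents that add atoms: mCPBA, O=C(OO)c1cccc(Cl)c1
Why: Prilezhaev epoxidation; the two trisubstituted alkenes are the only sites nucleophilic enough for the peracid at 0 °C. The epoxide centres form without control, which is harmless because they are destroyed in step 10.

Step 9
Reactants: 16 bis-epoxide
Product: 17 3,5'-bis[(2S)-5-hydroxy-6-methylhept-6-en-2-yl]-2,4'-dimethoxy-2',6-dimethylbiphenyl (carbinol epimers)
Conditions: Al(OiPr)3, toluene, 110 °C; then H2O
Reagents that add atoms: none
Why: Aluminium alkoxide-promoted isomerisation of a trisubstituted epoxide to an allylic alcohol; the C–O bond at the tertiary carbon breaks while a methyl hydrogen is removed through a cyclic syn transition state, giving the secondary 2-propenyl carbinol. The carbinol centres stay mixed and need not be defined.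

Step 10
Reactants: 17 biaryl bis(allylic alcohol)
Product: 18 bis-isopropenyl dimethyl ether (1S,4R,1'S,4'R), the 7,5'-linked dimer of (1S,4R)-8-methoxy-1,6-dimethyl-4-(prop-1-en-2-yl)-1,2,3,4-tetrahydronaphthalene
Conditions: BF3·OEt2 (0.3 equiv per carbinol), CH2Cl2 (high dilution), −60 to −20 °C
Reagents that add atoms: none
Why: BF3 coordinates each carbinol oxygen and ionises it to a 1-alkyl-2-methylallyl cation, and since both carbinol epimers give the same planar cation the mixture converges. The closest known reaction type is the intramolecular Friedel–Crafts allylic alkylation (cation–arene cyclisation) of a bisabolane side chain. Ring B closes as a six-membered ring by bonding of the near allyl terminus C4 to C4a, the 2-propenyl unit staying outside the ring, whereas bonding through the far CH2 terminus would need an eight-membered ring. Ring D closes in the same six-membered mode at C4a', the carbon between C8a' and the biaryl carbon C5'. Attack may be direct or may begin at the oxygen-activated ipso carbon (C8a, C8a') to give a spiro arenium ion, from which the allylic carbon C4, the better migrating group, shifts to C4a; a shift of C1 instead would place the 2-propenyl carbon next to oxygen, so this is the regiochemical point to watch. C4 and C4' are set under control of C1 and C1': in the half-chair transition state the C1 methyl is pseudoaxial to avoid the C8 methoxy group and the 2-propenyl group is expected to be pseudoaxial to avoid the peri group (H on C5 in ring B, all of ring A on C5' in ring D), which is the 1,4-trans arrangement (4R, 4'R). The step needs site selectivity on each arene, secured because C8 and C8' carry methoxy, and C- over O-alkylation, secured by the methyl ethers; low temperature and a substoichiometric Lewis acid limit acid-promoted drift of the new double bonds toward C4.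

Step 11
Reactants: 18 bis-isopropenyl dimethyl ether
Product: 19 7,5'-linked dimer of (1S,4R)-8-methoxy-1,6-dimethyl-4-(propan-2-yl)-1,2,3,4-tetrahydronaphthalene (target dimethyl ether)
Conditions: H2 (1–4 atm), RhCl(PPh3)3 (cat.), toluene–EtOH, rt
Reagents that add atoms: none
Why: Homogeneous hydrogenation with RhCl(PPh3)3 reduces 1,1-disubstituted alkenes without hydrogenolysis and with little double-bond migration, so the allylic and benzylic centres C4 and C4' keep their configuration. No new stereocentre is formed.

Step 12
Reactants: 19 target dimethyl ether
Product: 20 CNP0145304.1 [(5R,5'R,8S,8'S)-3,3',8,8'-tetramethyl-5,5'-di(propan-2-yl)-5,5',6,6',7,7',8,8'-octahydro-[2,4'-binaphthalene]-1,1'-diol]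
Conditions: BBr3, CH2Cl2, −78 to 0 °C; then H2O
Reagents that add atoms: none
Why: Lewis-acid cleavage of aryl methyl ethers (O-complexation, then bromide attack on methyl); no alkene is left to add HBr and the benzylic C–H centres are not ionised at this temperature. Hydrolysis of the aryl borates gives the diphenol.

## Compound list

1 | 2-bromo-3-methylanisole | COc1cccc(C)c1Br | starting material
2 | (4-methoxy-2-methylphenyl)boronic acid | COc1ccc(B(O)O)c(C)c1 | starting material
3 | 2,4'-dimethoxy-2',6-dimethylbiphenyl | Cc1cccc(OC)c1-c1ccc(OC)cc1C | intermediate
4 | 3,5'-dilithio-2,4'-dimethoxy-2',6-dimethylbiphenyl (lithium on C8a and C8a'; formed in the flask) | Cc1ccc([Li])c(OC)c1-c1cc([Li])c(OC)cc1C | intermediate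
5 | 3,5'-diacetyl-2,4'-dimethoxy-2',6-dimethylbiphenyl | Cc1ccc(C(C)=O)c(OC)c1-c1cc(C(C)=O)c(OC)cc1C | intermediate
6 | (1S,1'S)-1,1'-(2,4'-dimethoxy-2',6-dimethylbiphenyl-3,5'-diyl)di(ethan-1-ol) | Cc1ccc([C@H](C)O)c(OC)c1-c1cc([C@H](C)O)c(OC)cc1C | intermediate
7 | N,N-diisopropylcarbamoyl chloride | CC(C)N(C(C)C)C(=O)Cl | starting material
8 | (1S,1'S)-bis(N,N-diisopropylcarbamate) of 6 | Cc1ccc([C@H](C)OC(=O)N(C(C)C)C(C)C)c(OC)c1-c1cc([C@H](C)OC(=O)N(C(C)C)C(C)C)c(OC)cc1C | intermediate
9 | 5-bromo-2-methylpent-2-ene | CC(C)=CCCBr | starting material
10 | (4-methylpent-3-en-1-yl)magnesium bromide (formed in the flask) | CC(C)=CCC[Mg]Br | intermediate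
11 | 4,4,5,5-tetramethyl-2-(4-methylpent-3-en-1-yl)-1,3,2-dioxaborolane | CC(C)=CCCB1OC(C)(C)C(C)(C)O1 | intermediate
12 | dilithiated bis-carbamate, lithium in place of each benzylic hydrogen of 8 with retention (formed in the flask) | Cc1ccc([C@]([Li])(C)OC(=O)N(C(C)C)C(C)C)c(OC)c1-c1cc([C@]([Li])(C)OC(=O)N(C(C)C)C(C)C)c(OC)cc1C | intermediate
13 | dilithium bis-boronate complex, each benzylic carbon of 12 bonded to the boron of one molecule of 11 (formed in the flask) | Cc1ccc([C@]([B-]2(CCC=C(C)C)OC(C)(C)C(C)(C)O2)(C)OC(=O)N(C(C)C)C(C)C)c(OC)c1-c1cc([C@]([B-]2(CCC=C(C)C)OC(C)(C)C(C)(C)O2)(C)OC(=O)N(C(C)C)C(C)C)c(OC)cc1C.[Li+].[Li+] | intermediate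
14 | 3,5'-bis[(2S)-6-methyl-2-(4,4,5,5-tetramethyl-1,3,2-dioxaborolan-2-yl)hept-5-en-2-yl]-2,4'-dimethoxy-2',6-dimethylbiphenyl | Cc1ccc([C@@](B2OC(C)(C)C(C)(C)O2)(C)CCC=C(C)C)c(OC)c1-c1cc([C@@](B2OC(C)(C)C(C)(C)O2)(C)CCC=C(C)C)c(OC)cc1C | intermediate
15 | 3,5'-bis[(2S)-6-methylhept-5-en-2-yl]-2,4'-dimethoxy-2',6-dimethylbiphenyl | Cc1ccc([C@@H](C)CCC=C(C)C)c(OC)c1-c1cc([C@@H](C)CCC=C(C)C)c(OC)cc1C | intermediate
16 | 3,5'-bis[(2S)-4-(3,3-dimethyloxiran-2-yl)butan-2-yl]-2,4'-dimethoxy-2',6-dimethylbiphenyl (epoxide epimers) | Cc1ccc([C@@H](C)CCC2OC2(C)C)c(OC)c1-c1cc([C@@H](C)CCC2OC2(C)C)c(OC)cc1C | intermediate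
17 | 3,5'-bis[(2S)-5-hydroxy-6-methylhept-6-en-2-yl]-2,4'-dimethoxy-2',6-dimethylbiphenyl (carbinol epimers) | Cc1ccc([C@@H](C)CCC(O)C(C)=C)c(OC)c1-c1cc([C@@H](C)CCC(O)C(C)=C)c(OC)cc1C | intermediate
18 | 7,5'-linked dimer of (1S,4R)-8-methoxy-1,6-dimethyl-4-(prop-1-en-2-yl)-1,2,3,4-tetrahydronaphthalene | Cc1cc2c(c(OC)c1-c1c(C)cc(OC)c3c1[C@@H](C(C)=C)CC[C@@H]3C)[C@@H](C)CC[C@@H]2C(C)=C | intermediate
19 | 7,5'-linked dimer of (1S,4R)-8-methoxy-1,6-dimethyl-4-(propan-2-yl)-1,2,3,4-tetrahydronaphthalene | Cc1cc2c(c(OC)c1-c1c(C)cc(OC)c3c1[C@@H](C(C)C)CC[C@@H]3C)[C@@H](C)CC[C@@H]2C(C)C | intermediate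
20 | CNP0145304.1, 7,5'-linked dimer of (1S,4R)-8-hydroxycalamenene | Cc1cc2c(c(O)c1-c1c(C)cc(O)c3c1[C@@H](C(C)C)CC[C@@H]3C)[C@@H](C)CC[C@@H]2C(C)C | target

## Step count and least certain steps

Total step count: 12. Longest linear sequence: 11 steps (steps 1–4 and 6–12 from 1 or 2); step 5 is a one-step side branch.

**Step 10 (key step).** The most likely failure is poor facial selectivity at C4 and C4', giving cis rings beside trans, made worse by acid-promoted drift of the 2-propenyl double bonds into conjugation, which erases C4. The 1,4-induction rests only on a conformational preference, and in ring B the peri group is merely a hydrogen. Closure of ring D at the crowded C4a' may also lag behind ring B. The fallback sets out from 15 and comes back at 19, with C4 and C4' set by a catalyst instead of by the substrate. Oxidative cleavage of both alkenes of 15 (OsO4 cat., KHSO5 as 2KHSO5·KHSO4·K2SO4, DMF) would give the bis(4-arylpentanoic acid) F1. Intramolecular Friedel–Crafts acylation (P2O5 in MeSO3H) at C4a and C4a' would give the bis(4-methyl-1-tetralone) F2. Addition of i-PrMgCl in the presence of CeCl3 would give the bis(tertiary benzylic alcohol) F3, and dehydration (TsOH, toluene, 80 °C) would give the bis(1,2-dihydronaphthalene) F4 with C3=C4 and C3'=C4' double bonds. Asymmetric hydrogenation of F4 with a chiral iridium N,P-ligand complex such as [Ir(cod)(t-Bu-PHOX)]BArF, ligand enantiomer chosen for 4R and 4'R, would deliver 19.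

**Step 2.** The most likely failure is metalation at the wrong ortho carbon of ring C (C7' instead of C8a') or an incomplete second metalation, together with proton transfer from the acetyl donor to the aryllithium. The methyl group on C6' shields C7' only moderately, and the second lithiation must occur on an already anionic molecule. The fallback sets out from 1 and comes back at 5, with the ring C acetyl group in place before the biaryl is made. Bromine–lithium exchange on 1 (n-BuLi, THF, −78 °C), B(Oi-Pr)3 and aqueous acid would give (2-methoxy-6-methylphenyl)boronic acid F5. Purchased 1-(5-bromo-2-methoxy-4-methylphenyl)ethanone F6 would be protected as its 1,3-dioxolane, 2-(5-bromo-2-methoxy-4-methylphenyl)-2-methyl-1,3-dioxolane F7 (ethylene glycol, TsOH, toluene, reflux). Suzuki–Miyaura coupling of F5 with F7 under the conditions of step 1 would give the biaryl ketal F8. A single ortho-lithiation and acetylation at C8a of ring A, the only unhindered carbon ortho to a methoxy group, would give the keto ketal F9, and aqueous HCl would remove the dioxolane and give 5.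

**Step 6.** The most likely failure is loss of configurational integrity at C1 or C1' through reversible boronate formation and slow migration at the ortho-methoxy-substituted benzylic centres, or incomplete lithiation of the second carbamate. Each centre has to pass three stereospecific events and the two sites must both succeed. The fallback sets out from 6 and comes back at 15; 6 may then be used in any configuration because the coupling is stereoconvergent. SOCl2 (CH2Cl2, 0 °C) would give the bis(1-chloroethyl) biaryl F10. Nickel-catalysed enantioconvergent Negishi coupling of F10 (NiBr2·diglyme, chiral i-Pr-Pybox ligand chosen for the S,S product, DMA, 0 °C) with the homoprenylzinc reagent (4-methylpent-3-en-1-yl)zinc bromide F11, made from 9 and Zn, would give 15.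

**Step 9.** The most likely failure is a different course of epoxide opening at 110 °C: a 1,2-hydride shift to the isopropyl ketone, or proton loss from C3 giving the tertiary allylic alcohol, which would ionise to the wrong cation in step 10. The fallback sets out from 15 and comes back at 17. Lemieux–Johnson cleavage of 15 (OsO4 cat., NaIO4, 2,6-lutidine, dioxane–H2O) would give the bis-aldehyde F12, and addition of CH2=C(CH3)MgBr (THF, −78 °C) to F12 would give 17 as the same mixture of carbinol epimers.

## Further compounds

F1 | step 10 | 3,5'-bis[(2S)-4-carboxybutan-2-yl]-2,4'-dimethoxy-2',6-dimethylbiphenyl (bis-acid) | Cc1ccc([C@@H](C)CCC(O)=O)c(OC)c1-c1cc([C@@H](C)CCC(O)=O)c(OC)cc1C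
F2 | step 10 | biaryl bis(4-methyl-1-tetralone), C4 and C4' as carbonyl carbons, (1S,1'S) | Cc1cc2c(c(OC)c1-c1c(C)cc(OC)c3c1C(=O)CC[C@@H]3C)[C@@H](C)CCC2=O
F3 | step 10 | biaryl bis(tertiary benzylic alcohol), isopropyl and hydroxyl on C4 and C4' | Cc1cc2c(c(OC)c1-c1c(C)cc(OC)c3c1C(O)(C(C)C)CC[C@@H]3C)[C@@H](C)CCC2(O)C(C)C
F4 | step 10 | biaryl bis(4-isopropyl-1-methyl-1,2-dihydronaphthalene), C3=C4 and C3'=C4' | Cc1cc2c(c(OC)c1-c1c(C)cc(OC)c3c1C(C(C)C)=CC[C@@H]3C)[C@@H](C)CC=C2C(C)C
F5 | step 2 | (2-methoxy-6-methylphenyl)boronic acid | COc1cccc(C)c1B(O)O
F6 | step 2 | 1-(5-bromo-2-methoxy-4-methylphenyl)ethanone (purchased) | COc1cc(C)c(Br)cc1C(C)=O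
F7 | step 2 | 2-(5-bromo-2-methoxy-4-methylphenyl)-2-methyl-1,3-dioxolane | COc1cc(C)c(Br)cc1C1(C)OCCO1
F8 | step 2 | biaryl ketal, 3 carrying the 2-methyl-1,3-dioxolan-2-yl group on C8a' | Cc1cccc(OC)c1-c1cc(C2(C)OCCO2)c(OC)cc1C
F9 | step 2 | biaryl keto ketal, acetyl on C8a and dioxolane on C8a' | Cc1ccc(C(C)=O)c(OC)c1-c1cc(C2(C)OCCO2)c(OC)cc1C
F10 | step 6 | 3,5'-bis(1-chloroethyl)-2,4'-dimethoxy-2',6-dimethylbiphenyl | Cc1ccc(C(C)Cl)c(OC)c1-c1cc(C(C)Cl)c(OC)cc1C
F11 | step 6 | (4-methylpent-3-en-1-yl)zinc bromide | CC(C)=CCC[Zn]Br
F12 | step 9 | 3,5'-bis[(2S)-5-oxopentan-2-yl]-2,4'-dimethoxy-2',6-dimethylbiphenyl (bis-aldehyde) | Cc1ccc([C@@H](C)CCC=O)c(OC)c1-c1cc([C@@H](C)CCC=O)c(OC)cc1C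
A1 | alternative 1 | C5'-bromo aryl ester linking O8 of the ring A/B half to the C6' carboxyl carbon of the ring C/D half | Cc1cc2c(c(OC(=O)c3cc(OC)c4c(c3Br)[C@@H](C(C)C)CC[C@@H]4C)c1)[C@@H](C)CC[C@@H]2C(C)C
A2 | alternative 1 | bridged biaryl lactone (benzo[c]chromen-6-one core, 8'-methyl ether) | Cc1cc2c(c3OC(=O)c4cc(OC)c5c(c4-c13)[C@@H](C(C)C)CC[C@@H]5C)[C@@H](C)CC[C@@H]2C(C)C
A3 | alternative 2 | aryl alkyne tethered to a 2-silyloxy diene (open rings C and D) | Cc1cc2c(c(OC)c1C#C[C@@H](C(C)C)CC[C@H](C)/C=C(O[Si](C)(C)C(C)(C)C)/C=C/C)[C@@H](C)CC[C@@H]2C(C)C
A4 | alternative 2 | target 8-methyl 8'-silyl bis-ether | Cc1cc2c(c(OC)c1-c1c(C)cc(O[Si](C)(C)C(C)(C)C)c3c1[C@@H](C(C)C)CC[C@@H]3C)[C@@H](C)CC[C@@H]2C(C)C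
A5 | alternative 3 | biaryl bis(3-methylindan-1-one) dimethyl ether | Cc1cc2c(c(OC)c1-c1c(C)cc(OC)c3c1C(=O)C[C@@H]3C)[C@@H](C)CC2=O
A6 | alternative 3 | 1-diazo-2-methylpropane | CC(C)C=[N+]=[N-]
A7 | alternative 3 | biaryl bis(1-isopropyl-4-methyl-2-tetralone) dimethyl ether, trans in each ring | Cc1cc2c(c(OC)c1-c1c(C)cc(OC)c3c1[C@@H](C(C)C)C(=O)C[C@@H]3C)[C@@H](C)CC(=O)[C@@H]2C(C)C
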